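**Plan**

1. Locants (briarane): ring A = C1, C10–C14 (C15 methyl on C1, C20 methylene on C11); ten-membered ring = C1–C10 (C16 methylene on C5); oxane = O, C4–C8; lactone = C7, C8, C17 (C18 methyl), C19.
2. Retrosynthesis: the acetates and the free C3–OH are adjusted last and C14–OAc comes from a C14 acetyl group (Baeyer–Villiger). C13–C14 and C1–C10 are then cut together ([4+2] of diene C10=C11–C12=C13 with dienophile C1=C14). Next come C2–C3 (furyllithium + aldehyde) and the C9 arm (vinyl addition, enyne metathesis). The oxane–lactone core goes back to a furan (cuts at O–C8, C8–C17, O7–C19).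
3. Forward: furan → Achmatowicz pyranone (oxane) → C8 quaternary centre → lactone and chloride → C3 arm (a second furan) → C9 arm (silicon-tethered diene) → ring A and the ten-membered ring in one operation → acetate pattern.
4. Enabling feature: the ether oxygen bridging C4 and C8 (cis-2,6-disubstituted oxane O/C4–C8) holds the C1–C3 arm and the C9–C13 arm on one face. The ten-membered ring therefore only has to close as an eight-membered oxacycle (C1, C2, C3, C4, O, C8, C9, C10) while ring A forms.
5. Helpers, removed later: a furan ring as latent cis-enedione (fixes the C14 substituent cis to C2; its acetyl group becomes the C14 acetate); an oxasilin ring O9–Si–C20 (fixes diene geometry, holds O9 in the diene plane, later gives C11=C20).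
6. Stereochemistry: C4 (Noyori transfer hydrogenation) and C9 (CBS reduction) by catalyst control; C8, C7, C6, C17 and C3 relayed from C4; C1, C10 and C14 set together in the cycloaddition from C9; C2 from C3.

Key step: step 26

Remark: TBS = tert-butyldimethylsilyl, PMB = 4-methoxybenzyl, TIPS = triisopropylsilyl; the addition in step 8 is assumed to be unselective at C17, which step 12 then sets.

**Route**

Step 1
Reactants: 1 furfuryl alcohol
Product: 2 tert-butyl(furan-2-ylmethoxy)dimethylsilane
Conditions: TBSCl, imidazole, DMF, 23 °C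
Reagents that add atoms: tert-butyldimethylsilyl chloride CC(C)(C)[Si](C)(C)Cl
Why: Standard silylation of a primary alcohol; the ether carries the future C9 oxygen through the lithiation of step 3.

Step 2
Reactants: 3 2-chloro-N-methoxy-N-methylacetamide; 4 4-methoxybenzyl alcohol
Product: 6 N-methoxy-2-[(4-methoxybenzyl)oxy]-N-methylacetamide, via sodium 4-methoxybenzyl alkoxide 5 (not isolated)
Conditions: NaH, THF, 0 °C; then 3, Bu4NI (cat.), 0 → 23 °C
Reagents that add atoms: none
Why: Williamson ether synthesis on an α-chloro amide, which is an activated SN2 electrophile.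

Step 3
Reactants: 2 tert-butyl(furan-2-ylmethoxy)dimethylsilane; 6 PMB-oxy Weinreb amide
Product: 8 1-[5-(TBSO-methyl)furan-2-yl]-2-(PMB-oxy)ethanone, via lithiated furan 7 (not isolated)
Conditions: n-BuLi, THF, −78 → 0 °C; then 6, −78 °C; AcOH
Reagents that add atoms: none
Why: Lithiation of the furan at its free α-position (C5) and Weinreb ketone synthesis, whose chelated tetrahedral adduct prevents over-addition.

Step 4
Reactants: 8 furyl ketone
Product: 9 (S)-1-[5-(TBSO-methyl)furan-2-yl]-2-(PMB-oxy)ethanol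
Conditions: RuCl(p-cymene)[(S,S)-TsDPEN] (1 mol %), HCO2H/Et3N (5:2), CH2Cl2, 23 °C
Reagents that add atoms: none
Why: Noyori asymmetric transfer hydrogenation of a heteroaryl ketone; the (S,S) catalyst should give the (S) carbinol, which is C4 of the target.

Step 5
Reactants: 9 (S)-furyl carbinol
Product: 10 (2S)-6-hydroxy-2-(PMBO-methyl)-6-(TBSO-methyl)-2H-pyran-3(6H)-one (both C8 anomers)
Conditions: NBS, NaHCO3, NaOAc, THF/H2O (4:1), 0 °C
Reagents that add atoms: water O
Why: Achmatowicz rearrangement turns the furyl carbinol into the oxane (O, C4–C8) with C5 as ketone, C6=C7 as alkene and C8 as ketal, leaving C4 untouched.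

Step 6
Reactants: 10 pyranone hemiketal
Product: 11 C8 acetate of 10 (both anomers)
Conditions: Ac2O, Et3N, DMAP (cat.), CH2Cl2, 0 °C
Reagents that add atoms: acetic anhydride CC(=O)OC(C)=O
Why: DMAP-catalysed acylation gives the ketal a leaving group for the ionisation in step 8.

Step 7
Reactants: 12 tert-butyl propionate
Product: 14 1-tert-butoxy-1-(trimethylsilyloxy)prop-1-ene (E/Z mixture), via lithium ester enolate 13 (not isolated)
Conditions: LiN(iPr)2, THF, −78 °C; Me3SiCl, −78 → 23 °C
Reagents that add atoms: chlorotrimethylsilane C[Si](C)(C)Cl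
Why: O-silylation of an ester enolate gives the silyl ketene acetal that will deliver C17, C18 and C19.

Step 8
Reactants: 11 ketal acetate; 14 silyl ketene acetal
Product: 15 enone ester: oxane with C5 ketone, C6=C7, and C8 bearing CH2OTBS (cis to the C4 arm) and CH(CH3)CO2tBu (trans); C17 epimers
Conditions: BF3·OEt2, CH2Cl2, −78 °C
Reagents that add atoms: none
Why: Lewis-acid ionisation to the C8 oxocarbenium ion and Mukaiyama-type C-glycosylation, in which axial attack trans to the pseudo-equatorial C4 substituent should set the quaternary centre C8.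

Step 9
Reactants: 15 enone ester
Product: 16 6,7-epoxy ketone (epoxide on the face of the C8 CH2OTBS group)
Conditions: t-BuOOH, DBU, CH2Cl2, 0 °C
Reagents that add atoms: tert-butyl hydroperoxide CC(C)(C)OO
Why: Weitz–Scheffer nucleophilic epoxidation, in which the peroxide adds to C7 anti to the pseudo-axial propionate chain on C8.

Step 10
Reactants: 16 epoxy ketone
Product: 17 γ-lactone (O7–C19) with C5 ketone and C6 hydroxyl trans to O7; C17 epimers
Conditions: BF3·OEt2, CH2Cl2, −40 → 0 °C
Reagents that add atoms: none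
Why: Lewis-acid epoxide opening by the tert-butyl ester carbonyl (5-exo, inversion at C7, loss of isobutene) closes the cis-fused lactone and leaves the C6 oxygen on the opposite face, while the ketone disfavours attack at C6.

Step 11
Reactants: 17 hydroxy lactone ketone
Product: 18 5(16)-methylene 6-alcohol; C17 epimers
Conditions: Zn, CH2Br2, TiCl4 (pre-formed reagent), THF/CH2Cl2, 0 → 23 °C
Reagents that add atoms: dibromomethane BrCBr
Why: Takai–Lombardo methylenation is non-basic and ketone-selective, so the lactone survives and the β-acyloxy ketone is not eliminated.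

Step 12
Reactants: 18 methylene alcohol (C17 epimers)
Product: 20 (17R) lactone, via dilithium alkoxide enolate 19 (not isolated)
Conditions: LiN(SiMe3)2 (2.5 equiv), THF, −78 °C; then AcOH, −78 °C
Reagents that add atoms: none
Why: Kinetic protonation of the lactone enolate from the convex face of the cis-fused bicycle (the face of H7 and the C8 CH2OTBS group) should place C18 on the concave face, cis to the oxane oxygen.

Step 13
Reactants: 20 (17R) allylic alcohol
Product: 21 (6S) allylic chloride (Cl cis to O7)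
Conditions: PPh3, Cl3CC(O)CCl3, CH2Cl2, 0 °C
Reagents that add atoms: hexachloroacetone ClC(Cl)(Cl)C(=O)C(Cl)(Cl)Cl
Why: Appel-type chlorination with PPh3/hexachloroacetone converts secondary allylic alcohols to chlorides by SN2 inversion without allylic transposition, which sets C6.

Step 14
Reactants: 21 allylic chloride
Product: 22 primary alcohol at the C3 carbon
Conditions: DDQ, CH2Cl2/pH 7 buffer (10:1), 0 °C
Reagents that add atoms: none
Why: Oxidative cleavage of the PMB ether, which leaves the TBS ether, the lactone and the allylic chloride untouched.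

Step 15
Reactants: 22 primary alcohol
Product: 23 C3 aldehyde
Conditions: Dess–Martin periodinane, NaHCO3, CH2Cl2, 0 → 23 °C
Reagents that add atoms: none
Why: Dess–Martin oxidation under buffered, non-epimerising conditions; the aldehyde is used directly.

Step 16
Reactants: 23 C3 aldehyde; 24 2,4-dimethylfuran
Product: 26 (3R) furyl carbinol, via (3,5-dimethylfuran-2-yl)lithium 25 (not isolated)
Conditions: 24, n-BuLi, THF, 0 °C; then 23, −78 °C; AcOH
Reagents that add atoms: none
Why: Organolithium addition to an α-alkoxy aldehyde under non-chelating conditions (Felkin–Anh) should give the 3,4-anti carbinol, and the aldehyde reacts far faster than the lactone at −78 °C.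

Step 17
Reactants: 26 furyl carbinol
Product: 27 3-O-TIPS ether
Conditions: TIPSOTf, 2,6-lutidine, CH2Cl2, −78 → 0 °C
Reagents that add atoms: triisopropylsilyl triflate CC(C)[Si](OS(=O)(=O)C(F)(F)F)(C(C)C)C(C)C
Why: Silylation protects O3 until the last step and prevents an Achmatowicz-type reaction of the furyl carbinol in step 26.

Step 18
Reactants: 27 TIPS ether
Product: 28 primary alcohol at the C9 carbon
Conditions: HF·pyridine, pyridine, THF, 0 °C
Reagents that add atoms: none
Why: Buffered HF·pyridine cleaves a primary TBS ether selectively in the presence of a secondary TIPS ether.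

Step 19
Reactants: 28 primary alcohol
Product: 29 C9 aldehyde
Conditions: Dess–Martin periodinane, NaHCO3, CH2Cl2, 0 → 23 °C
Reagents that add atoms: none
Why: Dess–Martin oxidation; the aldehyde sits on the quaternary carbon C8 and cannot epimerise.

Step 20
Reactants: 29 C9 aldehyde
Product: 30 C9 vinyl carbinols (both epimers)
Conditions: CH2=CHMgBr, THF, −78 °C; AcOH
Reagents that add atoms: vinylmagnesium bromide C=C[Mg]Br
Why: Grignard addition, chemoselective for the aldehyde over the lactone at low temperature; the C9 configuration is set in step 22.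

Step 21
Reactants: 30 vinyl carbinols
Product: 31 C9 vinyl ketone
Conditions: Dess–Martin periodinane, NaHCO3, CH2Cl2, 0 °C
Reagents that add atoms: none
Why: Dess–Martin oxidation converges both epimers to one enone.

Step 22
Reactants: 31 vinyl ketone
Product: 32 (9S) vinyl carbinol
Conditions: (R)-2-methyl-CBS-oxazaborolidine (0.5 equiv), catecholborane, toluene, −78 °C
Reagents that add atoms: none
Why: Corey–Bakshi–Shibata 1,2-reduction, in which the fully substituted C8 is the large group and vinyl the small one, so the (R) catalyst should give the (S) alcohol.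

Step 23
Reactants: 33 propargyl bromide; 34 dichlorodimethylsilane
Product: 36 chlorodimethyl(prop-2-yn-1-yl)silane, via prop-2-ynylmagnesium bromide 35 (not isolated)
Conditions: Mg, ZnBr2 (cat.), Et2O, 0 °C; then Me2SiCl2 (3 equiv), −78 → 23 °C; distillation
Reagents that add atoms: none
Why: Silylation of the propargyl/allenyl Grignard reagent, which reacts with chlorosilanes at the propargylic terminus.

Step 24
Reactants: 32 (9S) vinyl carbinol; 36 chlorodimethyl(prop-2-yn-1-yl)silane
Product: 37 9-O-[dimethyl(prop-2-ynyl)silyl] ether of 32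
Conditions: imidazole, CH2Cl2, 0 °C
Reagents that add atoms: none
Why: Silyl ether formation attaches the temporary silicon tether that carries C20, C11 and C12.

Step 25
Reactants: 37 enyne silyl ether
Product: 38 oxasilin diene: ring O9–SiMe2–C20–C11=C10–C9 with vinyl (C12=C13) on C11
Conditions: second-generation Grubbs catalyst RuCl2(=CHPh)(PCy3)(H2IMes) (10 mol %), ethylene (1 atm), toluene, 60 °C
Reagents that add atoms: none
Why: Ring-closing enyne metathesis in the exo mode gives the six-membered 1-vinylcycloalkene, so C9 is held trans to C12 on C10=C11 and the hindered 1,1-disubstituted C5=C16 alkene and the furan do not take part.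

Step 26
Reactants: 38 oxasilin diene carrying the 3,5-dimethylfuran-2-yl group on C3
Product: 41 cycloadduct (ring A and ten-membered ring closed; C14 acetyl, C2 ketone, oxasilin ring fused at C9–C10–C11), via furan endoperoxide 39 (not isolated), via cis-enedione 40 (not isolated)
Conditions: O2, tetraphenylporphyrin (cat.), visible light, CH2Cl2, −78 °C; Me2S, −78 → 0 °C; then toluene (0.002 M), BHT, 40–60 °C
Reagents that add atoms: dioxygen O=O
Why: Singlet oxygen adds [4+2] across the electron-rich trisubstituted furan and Me2S reduces endoperoxide 39 to cis-enedione 40, whose C1=C14 bond then undergoes a concerted thermal intramolecular Diels–Alder reaction with the diene C10=C11–C12=C13 to form C1–C10 and C13–C14. The closest known reaction types are the photooxygenation of furans to cis-enediones and medium-ring-forming intramolecular Diels–Alder macrocyclisations of doubly activated dienophiles. Ring A closes by the [4+2] cycloaddition and the ten-membered carbocycle closes in the fused mode as an eight-membered oxacycle across the oxane, with the tether atom C2 exo. C14 follows from the cis geometry of the enedione (acetyl cis to C2); the trans ring fusion (C15 cis to C9, H10 trans to C15) follows from the exo-tether transition state with the methyl group and H14 endo; the absolute sense at C10, C1 and C14 is relayed from C9, because the oxasilin ring holds O9 in the diene plane so that C8, and with it the tethered dienophile, lies on one diene face. The step needs chemoselective oxidation of the furan, fused rather than bridged regiochemistry and exo rather than endo closure; these rest on the much higher singlet-oxygen reactivity of furans, on the ortho preference of the C10 substituent together with the shorter tether path, and on the strain of folding the oxane under the diene.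

Step 27
Reactants: 41 cycloadduct
Product: 43 9-alcohol with C11=C20 methylene (C14 acetyl, C2 ketone, 3-O-TIPS), via 9-O-silanol ether 42 (not isolated)
Conditions: TsOH·H2O, MeCN/H2O (20:1), 23 °C
Reagents that add atoms: none
Why: Protodesilylation of the allylsilane (SE2′): the proton adds at C12, the double bond moves to C11=C20 as the C20–Si bond breaks, and the labile Si–O9 bond is then hydrolysed.

Step 28
Reactants: 43 methyl ketone
Product: 44 14-acetate (C2 ketone, 9-OH, 3-O-TIPS)
Conditions: Me3SiOOSiMe3, SnCl4, trans-N,N′-bis(p-tolylsulfonyl)cyclohexane-1,2-diamine, 4 Å MS, CH2Cl2, −20 °C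
Reagents that add atoms: bis(trimethylsilyl) peroxide C[Si](C)(C)OO[Si](C)(C)C
Why: Baeyer–Villiger oxidation with a Lewis-acid-activated silyl peroxide, which spares C=C bonds; the secondary C14 migrates with retention in preference to methyl, and the far more hindered C2 ketone should react more slowly.

Step 29
Reactants: 44 C2 ketone
Product: 45 (2R) alcohol
Conditions: NaBH4, CeCl3·7H2O, MeOH, −40 °C
Reagents that add atoms: none
Why: Non-chelating hydride reduction of an α-silyloxy ketone (Felkin–Anh, 1,2-induction from C3) should give the 2,3-syn alcohol, and a small hydride is needed at this neopentyl carbonyl.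

Step 30
Reactants: 45 2,9-diol
Product: 46 2,9,14-triacetate 3-O-TIPS ether
Conditions: Ac2O, DMAP, pyridine, 40 °C
Reagents that add atoms: acetic anhydride CC(=O)OC(C)=O
Why: DMAP-catalysed acetylation of both free hydroxyls; any 14→2 acetyl migration in step 29 converges here.

Step 31
Reactants: 46 triacetate TIPS ether
Product: 47 CNP0280492.1
Conditions: HF·pyridine, pyridine/THF, 23 °C
Reagents that add atoms: none
Why: Desilylation with an acidic fluoride source frees O3 without the base-induced 2→3 acetyl migration and without touching the allylic chloride or the lactone.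

**Compound list**

1 | furfuryl alcohol | OCc1ccco1 | starting material
2 | tert-butyl(furan-2-ylmethoxy)dimethylsilane | CC(C)(C)[Si](C)(C)OCc1ccco1 | intermediate
3 | 2-chloro-N-methoxy-N-methylacetamide | CON(C)C(=O)CCl | starting material
4 | 4-methoxybenzyl alcohol | COc1ccc(CO)cc1 | starting material
5 | sodium 4-methoxybenzyl alkoxide (not isolated) | COc1ccc(C[O-])cc1.[Na+] | intermediate
6 | N-methoxy-2-[(4-methoxybenzyl)oxy]-N-methylacetamide | CON(C)C(=O)COCc1ccc(OC)cc1 | intermediate
7 | tert-butyl[(5-lithiofuran-2-yl)methoxy]dimethylsilane (not isolated) | CC(C)(C)[Si](C)(C)OCc1ccc([Li])o1 | intermediate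
8 | 1-[5-(TBSO-methyl)furan-2-yl]-2-(PMB-oxy)ethanone | O=C(COCc1ccc(OC)cc1)c1ccc(CO[Si](C)(C)C(C)(C)C)o1 | intermediate
9 | (S)-1-[5-(TBSO-methyl)furan-2-yl]-2-(PMB-oxy)ethanol | O[C@H](c1ccc(CO[Si](C)(C)C(C)(C)C)o1)COCc1ccc(OC)cc1 | intermediate
10 | (2S)-6-hydroxy-2-(PMBO-methyl)-6-(TBSO-methyl)-2H-pyran-3(6H)-one, C8 anomers | O=C1C=CC(O)(CO[Si](C)(C)C(C)(C)C)O[C@H]1COCc1ccc(OC)cc1 | intermediate
11 | C8 acetate of 10, C8 anomers | CC(=O)OC1(CO[Si](C)(C)C(C)(C)C)C=CC(=O)[C@H](COCc2ccc(OC)cc2)O1 | intermediate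
12 | tert-butyl propionate | CCC(=O)OC(C)(C)C | starting material
13 | lithium enolate of tert-butyl propionate (not isolated) | CC=C(O[Li])OC(C)(C)C | intermediate
14 | 1-tert-butoxy-1-(trimethylsilyloxy)prop-1-ene, E/Z mixture | CC=C(OC(C)(C)C)O[Si](C)(C)C | intermediate
15 | C8-quaternary enone tert-butyl ester, C17 epimers | CC(C)(C)[Si](C)(C)OC[C@]1(C(C)C(=O)OC(C)(C)C)C=CC(=O)[C@H](COCc2ccc(OC)cc2)O1 | intermediate
16 | 6,7-epoxy ketone, C17 epimers | CC(C)(C)[Si](C)(C)OC[C@]1(C(C)C(=O)OC(C)(C)C)[C@@H]2O[C@@H]2C(=O)[C@H](COCc3ccc(OC)cc3)O1 | intermediate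
17 | oxane-fused γ-lactone with C5 ketone and C6 hydroxyl, C17 epimers | CC(C)(C)[Si](C)(C)OC[C@@]12O[C@H](C(=O)[C@@H](O)[C@@H]1OC(=O)C2C)COCc1ccc(OC)cc1 | intermediate
18 | 5(16)-methylene 6-alcohol, C17 epimers | CC(C)(C)[Si](C)(C)OC[C@@]12O[C@H](C(=C)[C@@H](O)[C@@H]1OC(=O)C2C)COCc1ccc(OC)cc1 | intermediate
19 | dilithium 6-alkoxide lactone enolate of 18 (not isolated) | CC(C)(C)[Si](C)(C)OC[C@@]12O[C@H](C(=C)[C@@H](O[Li])[C@@H]1OC(O[Li])=C2C)COCc1ccc(OC)cc1 | intermediate
20 | (17R) lactone 6-alcohol | CC(C)(C)[Si](C)(C)OC[C@@]12O[C@H](C(=C)[C@@H](O)[C@@H]1OC(=O)[C@@H]2C)COCc1ccc(OC)cc1 | intermediate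
21 | (6S) allylic chloride | CC(C)(C)[Si](C)(C)OC[C@@]12O[C@H](C(=C)[C@H](Cl)[C@@H]1OC(=O)[C@@H]2C)COCc1ccc(OC)cc1 | intermediate
22 | primary alcohol at the C3 carbon | CC(C)(C)[Si](C)(C)OC[C@@]12O[C@H](C(=C)[C@H](Cl)[C@@H]1OC(=O)[C@@H]2C)CO | intermediate
23 | C3 aldehyde | CC(C)(C)[Si](C)(C)OC[C@@]12O[C@H](C(=C)[C@H](Cl)[C@@H]1OC(=O)[C@@H]2C)C=O | intermediate
24 | 2,4-dimethylfuran | Cc1cc(C)co1 | starting material
25 | (3,5-dimethylfuran-2-yl)lithium (not isolated) | Cc1cc(C)c([Li])o1 | intermediate
26 | (3R) 3,5-dimethylfuran-2-yl carbinol | CC(C)(C)[Si](C)(C)OC[C@@]12O[C@H](C(=C)[C@H](Cl)[C@@H]1OC(=O)[C@@H]2C)[C@@H](O)c1oc(C)cc1C | intermediate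
27 | 3-O-TIPS ether of 26 | CC(C)(C)[Si](C)(C)OC[C@@]12O[C@H](C(=C)[C@H](Cl)[C@@H]1OC(=O)[C@@H]2C)[C@@H](O[Si](C(C)C)(C(C)C)C(C)C)c1oc(C)cc1C | intermediate
28 | primary alcohol at the C9 carbon | OC[C@@]12O[C@H](C(=C)[C@H](Cl)[C@@H]1OC(=O)[C@@H]2C)[C@@H](O[Si](C(C)C)(C(C)C)C(C)C)c1oc(C)cc1C | intermediate
29 | C9 aldehyde | O=C[C@@]12O[C@H](C(=C)[C@H](Cl)[C@@H]1OC(=O)[C@@H]2C)[C@@H](O[Si](C(C)C)(C(C)C)C(C)C)c1oc(C)cc1C | intermediate
30 | C9 vinyl carbinols, both epimers | C=CC(O)[C@@]12O[C@H](C(=C)[C@H](Cl)[C@@H]1OC(=O)[C@@H]2C)[C@@H](O[Si](C(C)C)(C(C)C)C(C)C)c1oc(C)cc1C | intermediate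
31 | C9 vinyl ketone | C=CC(=O)[C@@]12O[C@H](C(=C)[C@H](Cl)[C@@H]1OC(=O)[C@@H]2C)[C@@H](O[Si](C(C)C)(C(C)C)C(C)C)c1oc(C)cc1C | intermediate
32 | (9S) vinyl carbinol | C=C[C@H](O)[C@@]12O[C@H](C(=C)[C@H](Cl)[C@@H]1OC(=O)[C@@H]2C)[C@@H](O[Si](C(C)C)(C(C)C)C(C)C)c1oc(C)cc1C | intermediate
33 | propargyl bromide | C#CCBr | starting material
34 | dichlorodimethylsilane | C[Si](C)(Cl)Cl | starting material
35 | prop-2-ynylmagnesium bromide (not isolated) | C#CC[Mg]Br | intermediate
36 | chlorodimethyl(prop-2-yn-1-yl)silane | C#CC[Si](C)(C)Cl | intermediate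
37 | 9-O-[dimethyl(prop-2-ynyl)silyl] ether of 32 | C=C[C@H](O[Si](C)(C)CC#C)[C@@]12O[C@H](C(=C)[C@H](Cl)[C@@H]1OC(=O)[C@@H]2C)[C@@H](O[Si](C(C)C)(C(C)C)C(C)C)c1oc(C)cc1C | intermediate
38 | oxasilin diene (2,2-dimethyl-4-vinyl-3,6-dihydro-2H-1,2-oxasilin-6-yl on C8) | C=CC1=C[C@H](O[Si](C)(C)C1)[C@@]12O[C@H](C(=C)[C@H](Cl)[C@@H]1OC(=O)[C@@H]2C)[C@@H](O[Si](C(C)C)(C(C)C)C(C)C)c1oc(C)cc1C | intermediate
39 | furan endoperoxide of 38 (not isolated) | C=CC1=C[C@H](O[Si](C)(C)C1)[C@@]12O[C@H](C(=C)[C@H](Cl)[C@@H]1OC(=O)[C@@H]2C)[C@@H](O[Si](C(C)C)(C(C)C)C(C)C)C12OOC(C)(O1)C=C2C | intermediate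
40 | cis-enedione, (Z)-C2(=O)–C1(CH3)=C14H–C(=O)CH3 (not isolated) | C=CC1=C[C@H](O[Si](C)(C)C1)[C@@]12O[C@H](C(=C)[C@H](Cl)[C@@H]1OC(=O)[C@@H]2C)[C@@H](O[Si](C(C)C)(C(C)C)C(C)C)C(=O)/C(C)=C\C(C)=O | intermediate
41 | cycloadduct with C14 acetyl, C2 ketone and fused oxasilin ring | C[Si]1(C)CC2=CC[C@H](C(C)=O)[C@@]3(C)[C@H]2[C@H](O1)[C@@]45O[C@H](C(=C)[C@H](Cl)[C@@H]4OC(=O)[C@@H]5C)[C@@H](O[Si](C(C)C)(C(C)C)C(C)C)C3=O | intermediate
42 | 9-O-(hydroxydimethylsilyl) ether of 43 (not isolated) | C=C1CC[C@H](C(C)=O)[C@@]2(C)[C@H]1[C@H](O[Si](C)(C)O)[C@@]13O[C@H](C(=C)[C@H](Cl)[C@@H]1OC(=O)[C@@H]3C)[C@@H](O[Si](C(C)C)(C(C)C)C(C)C)C2=O | intermediate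
43 | 9-alcohol with C11=C20 methylene, C14 acetyl, C2 ketone | C=C1CC[C@H](C(C)=O)[C@@]2(C)[C@H]1[C@H](O)[C@@]13O[C@H](C(=C)[C@H](Cl)[C@@H]1OC(=O)[C@@H]3C)[C@@H](O[Si](C(C)C)(C(C)C)C(C)C)C2=O | intermediate
44 | 14-acetate with C2 ketone and 9-OH | C=C1CC[C@H](OC(C)=O)[C@@]2(C)[C@H]1[C@H](O)[C@@]13O[C@H](C(=C)[C@H](Cl)[C@@H]1OC(=O)[C@@H]3C)[C@@H](O[Si](C(C)C)(C(C)C)C(C)C)C2=O | intermediate
45 | (2R) 2,9-diol 14-acetate | C=C1CC[C@H](OC(C)=O)[C@@]2(C)[C@H]1[C@H](O)[C@@]13O[C@H](C(=C)[C@H](Cl)[C@@H]1OC(=O)[C@@H]3C)[C@@H](O[Si](C(C)C)(C(C)C)C(C)C)[C@@H]2O | intermediate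
46 | 2,9,14-triacetate 3-O-TIPS ether | C=C1CC[C@H](OC(C)=O)[C@@]2(C)[C@H]1[C@H](OC(C)=O)[C@@]13O[C@H](C(=C)[C@H](Cl)[C@@H]1OC(=O)[C@@H]3C)[C@@H](O[Si](C(C)C)(C(C)C)C(C)C)[C@@H]2OC(C)=O | intermediate
47 | CNP0280492.1 | C=C1CC[C@H](OC(C)=O)[C@@]2(C)[C@H]1[C@H](OC(C)=O)[C@@]13O[C@H](C(=C)[C@H](Cl)[C@@H]1OC(=O)[C@@H]3C)[C@@H](O)[C@@H]2OC(C)=O | target

**Count and risks**

Total step count: 31. Longest linear sequence: 28 steps (steps 1, 3–6, 8–22, 24–31).

Steps most likely to fail:

1. Step 26. Singlet oxygen may not discriminate cleanly between the furan and the silyl diene, and the cis-enedione may isomerise or oligomerise before the slow medium-ring closure. The fallback reverses the order of unveiling and sets out from 37, which has no diene. Photooxygenation and Me2S reduction (conditions of step 26, −78 °C) give the cis-enedione enyne silyl ether F1. Ring-closing enyne metathesis (second-generation Grubbs catalyst, ethylene, toluene, 0.002 M, 60 °C) then generates diene 40 in the presence of its dienophile, so that it is consumed by the cycloaddition as it forms (tandem enyne metathesis/Diels–Alder). The route is rejoined at 41.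

2. Step 28. The Lewis-acid-activated peroxide may fail to add to the hindered methyl ketone, or the acid may trigger cationic reactions of the 11(20)-alkene. The fallback sets out from 43 and uses a peracid Baeyer–Villiger oxidation (CF3CO3H, Na2HPO4, CH2Cl2, 0 °C), accepting epoxidation of the unhindered 11(20)-alkene; the 5(16)-alkene is deactivated by the flanking C–Cl and C–O bonds. This gives the 14-acetate 11,20-epoxide F2. Stereospecific deoxygenation of the epoxide (triphenylphosphine selenide, CF3CO2H, CH2Cl2, 23 °C) restores the alkene and returns the route at 44.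

3. Step 29. The conformation of the ten-membered ring may override Felkin–Anh control and give poor facial selectivity at the C2 ketone. The fallback replaces external hydride by internal delivery and sets out from 44. Methanolysis of its single acetate (Mg(OMe)2, MeOH, 0 °C) gives the 9,14-diol 2-ketone F3. Directed reduction with Me4NBH(OAc)3 (AcOH/MeCN, −30 °C) delivers hydride from the O14-bound boron and should give the 1,3-anti 2,9,14-triol F4, which has the required 2R configuration. Peracetylation (Ac2O, DMAP, pyridine) returns the route at 46.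

Further compounds
F1 | step 26 | cis-enedione enyne silyl ether (furan of 37 opened) | C=C[C@H](O[Si](C)(C)CC#C)[C@@]12O[C@H](C(=C)[C@H](Cl)[C@@H]1OC(=O)[C@@H]2C)[C@@H](O[Si](C(C)C)(C(C)C)C(C)C)C(=O)/C(C)=C\C(C)=O
F2 | step 28 | 14-acetate 11,20-epoxide (C2 ketone, 9-OH, 3-O-TIPS) | C1OC12CC[C@H](OC(C)=O)[C@@]3(C)[C@H]2[C@H](O)[C@@]45O[C@H](C(=C)[C@H](Cl)[C@@H]4OC(=O)[C@@H]5C)[C@@H](O[Si](C(C)C)(C(C)C)C(C)C)C3=O
F3 | step 29 | 9,14-diol 2-ketone 3-O-TIPS ether | C=C1CC[C@H](O)[C@@]2(C)[C@H]1[C@H](O)[C@@]13O[C@H](C(=C)[C@H](Cl)[C@@H]1OC(=O)[C@@H]3C)[C@@H](O[Si](C(C)C)(C(C)C)C(C)C)C2=O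
F4 | step 29 | (2R) 2,9,14-triol 3-O-TIPS ether | C=C1CC[C@H](O)[C@@]2(C)[C@H]1[C@H](O)[C@@]13O[C@H](C(=C)[C@H](Cl)[C@@H]1OC(=O)[C@@H]3C)[C@@H](O[Si](C(C)C)(C(C)C)C(C)C)[C@@H]2O
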